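**Retrosynthetic overview**
1. Ring letters: A is the biaryl ring with O para to the axis, B the ring with OH next to the ether O, C the 1,4-disubstituted ether ring, and D the biaryl ring with O ortho to the axis. All four rings are bought, so the 16-membered macrocycle is the only ring formed; it is closed in the penultimate step, and only O-demethylation follows.
2. Key disconnection: the bond between the ring C carbon para to the ether oxygen and the neighbouring CH2 of the C–D bridge. It is closed by one-pot hydroboration and intramolecular B-alkyl Suzuki–Miyaura coupling of an open-chain D–A–B–C chloro-styrene.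
3. Enabling feature: the C–D bridge is ring C–CH2–CH2–ring D. The CH2 next to ring C is therefore the terminal carbon of a vinyl group on ring D, where 9-BBN places boron, and the para carbon of the aryl ether ring C can carry an inert chlorine from the first step onwards.
4. The open chain is built along a halogen ladder. The C–I bond of ring A serves the first B-alkyl Suzuki coupling (A–B bridge), the C–Br bond of ring A serves borylation and then the hindered A–D biaryl Suzuki coupling, and the C–Cl bond of ring C serves ring closure.
5. The B–O–C diaryl ether is made first, from isovanillin by Ullmann coupling. The ring D vinyl group comes from the formyl group of 2-bromo-3-methoxybenzaldehyde.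

Key step: step 8

Assumption: the target SMILES carries no stereodescriptor, so the A–D biaryl axis is treated as unspecified (racemic or conformationally mobile). There is no stereocentre to set.

**Step 1**
Reactants: 1 isovanillin (3-hydroxy-4-methoxybenzaldehyde); 2 1-chloro-4-iodobenzene
Product: 3 3-(4-chlorophenoxy)-4-methoxybenzaldehyde
Conditions: CuI (10 mol %), N,N-dimethylglycine·HCl (30 mol %), Cs2CO3, 1,4-dioxane, 90 °C
Reagents that add atoms: none
Why: In this ligand-accelerated Ullmann diaryl ether synthesis copper activates only the weaker C–I bond of 2, so the chlorine para to the new ether oxygen is kept as the silent handle for step 8.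

**Step 2**
Reactants: 3 3-(4-chlorophenoxy)-4-methoxybenzaldehyde
Product: 4 2-(4-chlorophenoxy)-4-ethenyl-1-methoxybenzene
Conditions: Ph3PCH3Br, KOt-Bu, THF, 0 °C to rt
Reagents that add atoms: methyltriphenylphosphonium bromide, C[P+](c1ccccc1)(c1ccccc1)c1ccccc1.[Br-]
Why: Wittig methylenation of an aromatic aldehyde with the non-stabilised ylide is general and touches neither the diaryl ether nor the aryl chloride.

**Step 3**
Reactants: 5 3-iodoanisole
Product: 6 1-bromo-2-iodo-4-methoxybenzene (4-bromo-3-iodoanisole)
Conditions: NBS, MeCN, 0 °C to rt, dark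
Reagents that add atoms: N-bromosuccinimide, O=C1CCC(=O)N1Br
Why: Electrophilic aromatic bromination with NBS in acetonitrile should go para to the methoxy group, the strongest director, which places bromine next to iodine.

**Step 4**
Reactants: 4 2-(4-chlorophenoxy)-4-ethenyl-1-methoxybenzene; 6 1-bromo-2-iodo-4-methoxybenzene
Product: 8 1-bromo-2-{2-[3-(4-chlorophenoxy)-4-methoxyphenyl]ethyl}-4-methoxybenzene, via B-alkyl-9-BBN borane 7 (not isolated)
Conditions: 9-BBN, THF, 0 °C to rt; then 6, PdCl2(dppf) (3 mol %), 3 M aq NaOH, THF, rt to 45 °C
Reagents that add atoms: 9-borabicyclo[3.3.1]nonane (9-BBN), [H]B1C2CCCC1CCC2 (its heavy atoms stay in 7 only; 8 keeps only its hydrogen)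
Why: In this one-pot hydroboration/B-alkyl Suzuki–Miyaura coupling 9-BBN puts boron on the terminal styrene carbon and zerovalent palladium inserts into C–I faster than into C–Br or C–Cl, so only the iodine-bearing carbon of 6 should be alkylated.

**Step 5**
Reactants: 8 1-bromo-2-{2-[3-(4-chlorophenoxy)-4-methoxyphenyl]ethyl}-4-methoxybenzene
Product: 9 2-(2-{2-[3-(4-chlorophenoxy)-4-methoxyphenyl]ethyl}-4-methoxyphenyl)-4,4,5,5-tetramethyl-1,3,2-dioxaborolane
Conditions: B2pin2, PdCl2(dppf) (5 mol %), KOAc, 1,4-dioxane, 90 °C
Reagents that add atoms: bis(pinacolato)diboron, CC1(C)OB(OC1(C)C)B1OC(C)(C)C(C)(C)O1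
Why: In this Miyaura borylation the dppf-ligated catalyst activates the aryl bromide but not the electron-rich aryl chloride, and KOAc is too weak a base to start Suzuki homocoupling.

**Step 6**
Reactants: 9 aryl pinacol boronate of step 5; 10 2-bromo-3-methoxybenzaldehyde
Product: 11 2'-{2-[3-(4-chlorophenoxy)-4-methoxyphenyl]ethyl}-4',6-dimethoxybiphenyl-2-carbaldehyde
Conditions: Pd(PPh3)4 (5 mol %), 2 M aq Na2CO3, DME, 85 °C
Reagents that add atoms: none
Why: In this Suzuki–Miyaura biaryl coupling the doubly flanked partner is the bromide, activated by its ortho formyl group, while the triphenylphosphine catalyst leaves the electron-rich C–Cl bond of ring C alone, and the tri-ortho-substituted axis forms without stereocontrol.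

**Step 7**
Reactants: 11 biaryl aldehyde of step 6
Product: 12 2'-{2-[3-(4-chlorophenoxy)-4-methoxyphenyl]ethyl}-2-ethenyl-4',6-dimethoxybiphenyl
Conditions: Ph3PCH3Br, KOt-Bu, THF, 0 °C to rt
Reagents that add atoms: methyltriphenylphosphonium bromide, C[P+](c1ccccc1)(c1ccccc1)c1ccccc1.[Br-]
Why: Wittig methylenation with the small non-stabilised ylide tolerates the hindered ortho position and installs the ring D vinyl group whose terminal carbon becomes the CH2 next to ring C.

**Step 8**
Reactants: 12 open-chain chloro-styrene of step 7
Product: 14 trimethyl ether of the target (16-membered macrocycle), via B-alkyl-9-BBN borane 13 (not isolated)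
Conditions: 9-BBN, THF, rt; H2O (destroys excess borane); then slow addition (syringe pump) to Pd(OAc)2 (15 mol %), SPhos (30 mol %), K3PO4, THF/H2O, 65 °C, about 1 mM final
Reagents that add atoms: 9-borabicyclo[3.3.1]nonane (9-BBN), [H]B1C2CCCC1CCC2 (its heavy atoms stay in 13 only; 14 keeps only its hydrogen)
Why: 9-BBN adds to the only alkene of 12 with boron on the terminal carbon (steric anti-Markovnikov control) to give 13; once base has turned it into the borate, SPhos-ligated zerovalent palladium inserts into the only carbon–halogen bond left, the C–Cl bond of ring C para to the ether oxygen, the alkyl group is handed over intramolecularly to divalent palladium, and reductive elimination forms the ring C–CH2 bond. The closest known reaction type is the one-pot hydroboration/B-alkyl Suzuki–Miyaura coupling, which is established for macrocyclisation (cyclophanes included) and, with bulky dialkylbiarylphosphines, for unactivated aryl chlorides. The one ring closed is the 16-membered macrocycle, by end-to-end sp3–sp2 coupling through a 17-membered palladacycle under pseudo-high dilution. No stereocentre is formed and the A–D axis stays unspecified. The step needs regioselective hydroboration, site-selective oxidative addition and ring closure in preference to chain growth: the first is secured by 9-BBN and the single vinyl group, the second by the fact that iodine and bromine were spent in steps 4 to 6, and the third by dilution, by the attachment of both arms ortho to the twisted biaryl axis and by the flexible saturated arm, which should accommodate the strain of the para-phenylene more easily than a stilbene or an alkyne. Fast reductive elimination from the bulky phosphine complex should hold back beta-hydride elimination, and the one operation sets the last C–C bond, the final oxidation level of the bridge and the macrocycle, so that only demethylation remains.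

**Step 9**
Reactants: 14 trimethyl ether of the target
Product: 16 target, via tris(dibromoboryl) aryl ether 15 (not isolated)
Conditions: BBr3, CH2Cl2, −78 °C to rt; then H2O, 0 °C
Reagents that add atoms: boron tribromide, BrB(Br)Br (its heavy atoms stay in 15 only)
Why: In this Lewis acid-mediated aryl methyl ether cleavage bromide attacks only the three O–CH3 carbons, whereas the diaryl ether has no sp3 carbon to attack and should survive, and water then frees the three phenols.

**Compound list**
1 | isovanillin (3-hydroxy-4-methoxybenzaldehyde) | COc1ccc(C=O)cc1O | starting material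
2 | 1-chloro-4-iodobenzene | Clc1ccc(I)cc1 | starting material
3 | 3-(4-chlorophenoxy)-4-methoxybenzaldehyde | COc1ccc(C=O)cc1Oc1ccc(Cl)cc1 | intermediate
4 | 2-(4-chlorophenoxy)-4-ethenyl-1-methoxybenzene | COc1ccc(C=C)cc1Oc1ccc(Cl)cc1 | intermediate
5 | 3-iodoanisole | COc1cccc(I)c1 | starting material
6 | 1-bromo-2-iodo-4-methoxybenzene | COc1ccc(Br)c(I)c1 | intermediate
7 | 9-{2-[3-(4-chlorophenoxy)-4-methoxyphenyl]ethyl}-9-borabicyclo[3.3.1]nonane | COc1ccc(CCB2C3CCCC2CCC3)cc1Oc1ccc(Cl)cc1 | intermediate
8 | 1-bromo-2-{2-[3-(4-chlorophenoxy)-4-methoxyphenyl]ethyl}-4-methoxybenzene | COc1ccc(Br)c(CCc2ccc(OC)c(Oc3ccc(Cl)cc3)c2)c1 | intermediate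
9 | 2-(2-{2-[3-(4-chlorophenoxy)-4-methoxyphenyl]ethyl}-4-methoxyphenyl)-4,4,5,5-tetramethyl-1,3,2-dioxaborolane | COc1ccc(B2OC(C)(C)C(C)(C)O2)c(CCc2ccc(OC)c(Oc3ccc(Cl)cc3)c2)c1 | intermediate
10 | 2-bromo-3-methoxybenzaldehyde | COc1cccc(C=O)c1Br | starting material
11 | 2'-{2-[3-(4-chlorophenoxy)-4-methoxyphenyl]ethyl}-4',6-dimethoxybiphenyl-2-carbaldehyde | COc1ccc(-c2c(C=O)cccc2OC)c(CCc2ccc(OC)c(Oc3ccc(Cl)cc3)c2)c1 | intermediate
12 | 2'-{2-[3-(4-chlorophenoxy)-4-methoxyphenyl]ethyl}-2-ethenyl-4',6-dimethoxybiphenyl | COc1ccc(-c2c(C=C)cccc2OC)c(CCc2ccc(OC)c(Oc3ccc(Cl)cc3)c2)c1 | intermediate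
13 | B-alkyl-9-BBN borane from 12 (boron on the terminal carbon of the former ring D vinyl group) | COc1ccc(-c2c(CCB3C4CCCC3CCC4)cccc2OC)c(CCc2ccc(OC)c(Oc3ccc(Cl)cc3)c2)c1 | intermediate
14 | trimethyl ether of the target | COc1ccc2c(c1)CCc1ccc(OC)c(c1)Oc1ccc(cc1)CCc1cccc(OC)c1-2 | intermediate
15 | tris(dibromoboryl) ether of the target | BrB(Br)Oc1ccc2c(c1)CCc1ccc(OB(Br)Br)c(c1)Oc1ccc(cc1)CCc1cccc(OB(Br)Br)c1-2 | intermediate
16 | target | Oc1ccc2c(c1)CCc1ccc(O)c(c1)Oc1ccc(cc1)CCc1cccc(O)c1-2 | target

**Step count**
Total step count: 9.
Longest linear sequence: 8 (steps 1, 2, 4, 5, 6, 7, 8, 9).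

**Steps most likely to fail**

Step 8 (key step).
- Risk: chain growth between molecules may outrun ring closure, because oxidative addition into the electron-rich C–Cl bond is slow at high dilution. Beta-hydride elimination or protodeboronation of the alkyl arm may also drain material.

Step 6.
- Risk: slow transmetalation at the tri-ortho-substituted centre may allow protodeboronation of the boronate. A more active ligand would erode the discrimination between C–Br and C–Cl.
- Fallback: it sets out from 8, bypasses steps 5 and 6 and comes back at 11, using palladium-free oxazoline-directed nucleophilic aromatic substitution (Meyers biaryl synthesis).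
- Magnesium insertion into the C–Br bond of 8 (Mg, LiCl, THF) should give the arylmagnesium bromide F1.
- F1 should displace the 2-methoxy group of commercial 2-(2,3-dimethoxyphenyl)-4,4-dimethyl-4,5-dihydro-1,3-oxazole F2 (THF, rt to reflux) to give the biaryl oxazoline F3.
- N-methylation (MeOTf, CH2Cl2) should give the N-methyloxazolinium triflate F4, and reduction (NaBH4, THF/MeOH, 0 °C) the N-methyloxazolidine F5.
- Hydrolysis (aq oxalic acid, THF) should release 11.

Step 4.
- Risk: discrimination between C–I and the neighbouring C–Br bond may be lost (double alkylation), or the C–I bond may be reduced after beta-hydride elimination.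
- Fallback: it sets out from 3, bypasses steps 2 to 4 and comes back at 8 without any palladium.
- A Michaelis–Arbuzov reaction of commercial 2-bromo-5-methoxybenzyl bromide F6 with P(OEt)3 (neat, 130 °C) should give diethyl (2-bromo-5-methoxybenzyl)phosphonate F7.
- Horner–Wadsworth–Emmons olefination of 3 (KOt-Bu, THF, 0 °C to rt) should give the (E)-stilbene F8.
- Diimide reduction (TsNHNH2, NaOAc, THF/H2O, reflux) should saturate the alkene while sparing C–Br and C–Cl, giving 8.

**Further compounds**
F1 | step 6 | arylmagnesium bromide from 8 | COc1ccc([Mg]Br)c(CCc2ccc(OC)c(Oc3ccc(Cl)cc3)c2)c1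
F2 | step 6 | 2-(2,3-dimethoxyphenyl)-4,4-dimethyl-4,5-dihydro-1,3-oxazole | COc1cccc(C2=NC(C)(C)CO2)c1OC
F3 | step 6 | biaryl oxazoline | COc1ccc(-c2c(C3=NC(C)(C)CO3)cccc2OC)c(CCc2ccc(OC)c(Oc3ccc(Cl)cc3)c2)c1
F4 | step 6 | N-methyloxazolinium triflate | COc1ccc(-c2c(C3=[N+](C)C(C)(C)CO3)cccc2OC)c(CCc2ccc(OC)c(Oc3ccc(Cl)cc3)c2)c1.[O-]S(=O)(=O)C(F)(F)F
F5 | step 6 | N-methyloxazolidine (aminal carbon unspecified, of no consequence) | COc1ccc(-c2c(C3OCC(C)(C)N3C)cccc2OC)c(CCc2ccc(OC)c(Oc3ccc(Cl)cc3)c2)c1
F6 | step 4 | 2-bromo-5-methoxybenzyl bromide | COc1ccc(Br)c(CBr)c1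
F7 | step 4 | diethyl (2-bromo-5-methoxybenzyl)phosphonate | CCOP(=O)(Cc1cc(OC)ccc1Br)OCC
F8 | step 4 | (E)-stilbene, dehydro form of 8 | COc1ccc(Br)c(/C=C/c2ccc(OC)c(Oc3ccc(Cl)cc3)c2)c1
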